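**Plan**

Retrosynthesis: remove N1–SO2Me and C2–SiMe3. Cut C2'–Br back to the C2'=O lactam of ring B. Cut N1–C2 and C3–Br of indole A together, back to an alkyne on C3a next to a sulfonamide on C7a. Then cut C3a–C(sp), C3a–I, C5–Br, N1'–C7a' and the N1'–C2' amide bond.
Enabling feature: indole A (N1–H, unprimed atoms) needs Br on C3, while C3' of the N1'-linked indole B must keep its hydrogen. Making N1–C2 and C3–Br from one alkyne, while ring B is still a lactam with an sp3 C3', removes any competition between the two pyrrole rings.
Forward: both benzene rings are bought. Acylation and copper-catalysed N-arylation close the lactam ring of B on N1'. The C7a amine, released from the nitro group, directs Br to C5 (para) and I to C3a (ortho). Alkyne and mesyl group follow, the pyrrole ring of A closes, and ring B is aromatised last.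
Stereochemistry: the target has no stereocentre, so nothing has to be set.

Key step: step 8

Assumption: the target SMILES fixes no sense for the hindered C4–N1' axis, so every compound with an ortho-substituted ring A on N1' is handled as a racemate about that axis.

**Step 1**
Reactants: 1 4-methoxy-3-nitroaniline; 2 2-(5-bromo-2-iodophenyl)acetic acid
Product: 4 2-(5-bromo-2-iodophenyl)-N-(4-methoxy-3-nitrophenyl)acetamide, via acid chloride 3 (not isolated)
Conditions: 2, (COCl)2, cat. DMF, CH2Cl2, 0 °C → rt, evaporate; then 1, pyridine, CH2Cl2, 0 °C → rt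
Reagents that add atoms: oxalyl chloride, O=C(Cl)C(=O)Cl (supplies the chlorine of 3; none of its atoms stays in 4)
Why: N-acylation of an aniline with an acid chloride, where the acid chloride makes up for the modest nucleophilicity of the meta-nitroaniline and pyridine, unlike a trialkylamine, keeps the arylacetyl chloride from forming the ketene.

**Step 2**
Reactants: 4 2-(5-bromo-2-iodophenyl)-N-(4-methoxy-3-nitrophenyl)acetamide
Product: 5 5-bromo-1-(4-methoxy-3-nitrophenyl)indolin-2-one
Conditions: CuI (10 mol %), N,N'-dimethylethylenediamine (20 mol %), K2CO3, toluene, 90 °C, argon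
Reagents that add atoms: none
Why: Intramolecular Goldberg amidation, a known route from 2-haloarylacetanilides to N-substituted oxindoles, in which five-membered closure at C–I outruns any intermolecular reaction at C–Br, and O-arylation to a benzoxazole cannot compete because ring A has no ortho halogen yet.

**Step 3**
Reactants: 5 5-bromo-1-(4-methoxy-3-nitrophenyl)indolin-2-one
Product: 6 1-(3-amino-4-methoxyphenyl)-5-bromoindolin-2-one
Conditions: Fe powder, AcOH, EtOH/H2O, 60 °C
Reagents that add atoms: none
Why: Béchamp reduction with iron in acetic acid converts the nitro group into the amine by electron transfer and spares the aryl bromide and the lactam, which catalytic hydrogenation might not.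

**Step 4**
Reactants: 6 1-(3-amino-4-methoxyphenyl)-5-bromoindolin-2-one
Product: 7 1-(5-amino-2-bromo-4-methoxyphenyl)-5-bromoindolin-2-one
Conditions: NBS (1.0 equiv), MeCN, −10 °C → 0 °C, dark
Reagents that add atoms: N-bromosuccinimide, O=C1CCC(=O)N1Br
Why: Electrophilic aromatic bromination directed by the free amine, where, as in 2-methoxyaniline itself, the carbon para to NH2 (the future C5) is the most activated and the less crowded of the two amine-activated sites, so one equivalent of NBS in the cold should be used up there before the lactam CH2 or ring B reacts.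

**Step 5**
Reactants: 7 1-(5-amino-2-bromo-4-methoxyphenyl)-5-bromoindolin-2-one
Product: 8 1-(3-amino-6-bromo-2-iodo-4-methoxyphenyl)-5-bromoindolin-2-one
Conditions: ICl (1.1 equiv), NaHCO3, CH2Cl2/MeOH, 0 °C → rt
Reagents that add atoms: iodine monochloride, ClI
Why: Electrophilic aromatic iodination in which, with the para site blocked, each of the two remaining ring A hydrogens is flanked by two substituents, so sterics cancel and the stronger donor directs iodine to the carbon ortho to NH2 (the future C3a) rather than the one ortho to OMe.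

**Step 6**
Reactants: 8 1-(3-amino-6-bromo-2-iodo-4-methoxyphenyl)-5-bromoindolin-2-one; 9 ethynyltrimethylsilane
Product: 10 1-{3-amino-6-bromo-4-methoxy-2-[(trimethylsilyl)ethynyl]phenyl}-5-bromoindolin-2-one
Conditions: PdCl2(PPh3)2 (5 mol %), CuI (5 mol %), Et3N/THF, 45 °C, argon
Reagents that add atoms: none
Why: Sonogashira coupling, in which zerovalent palladium inserts into C–I much faster than into either C–Br bond at this temperature, and coupling on the free aniline before sulfonylation avoids the spontaneous coupling–cyclisation typical of N-sulfonyl-2-iodoanilines.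

**Step 7**
Reactants: 10 1-{3-amino-6-bromo-4-methoxy-2-[(trimethylsilyl)ethynyl]phenyl}-5-bromoindolin-2-one
Product: 11 N-{4-bromo-3-(5-bromo-2-oxoindolin-1-yl)-6-methoxy-2-[(trimethylsilyl)ethynyl]phenyl}methanesulfonamide
Conditions: MsCl (1.2 equiv), pyridine, CH2Cl2, 0 °C → rt
Reagents that add atoms: methanesulfonyl chloride, CS(=O)(=O)Cl
Why: N-sulfonylation of a primary aniline in pyridine, which should stop at the monosulfonamide for an amine flanked by OMe and the alkyne, and which is too weakly basic to affect the C–Si bond or the lactam CH2.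

**Step 8**
Reactants: 11 N-{4-bromo-3-(5-bromo-2-oxoindolin-1-yl)-6-methoxy-2-[(trimethylsilyl)ethynyl]phenyl}methanesulfonamide
Product: 13 5-bromo-1-[3,5-dibromo-7-methoxy-1-(methylsulfonyl)-2-(trimethylsilyl)-1H-indol-4-yl]indolin-2-one, via C3-cuprated indole 12 (not isolated)
Conditions: CuBr2 (2.5 equiv), 2,6-lutidine (1.2 equiv), MeCN, 50–60 °C, argon
Reagents that add atoms: copper dibromide, Br[Cu]Br
Why: CuBr2 binds the C≡C bond on C3a as a π-acid, the sulfonamide nitrogen on C7a (its proton taken by lutidine) adds anti to the silyl-bearing alkyne carbon to form N1–C2 and a C3–Cu bond (12), and a second CuBr2 oxidises this divalent organocopper to the trivalent level, from which reductive elimination forms C3–Br and releases CuBr. The closest known reaction type is the copper dihalide-mediated halocyclisation of N-sulfonyl- and N-acyl-2-alkynylanilines to 3-haloindoles, and silyl-capped arylalkynes are known to close in the same sense in the related iodocyclisations. The one ring formed, the pyrrole ring of indole A, closes 5-endo-dig, since the 4-exo alternative is geometrically out of reach. No stereocentre is created. The step needs bromine on C3 and nowhere else: copper hands the halogen over at the carbon it has just metalated, so no free brominating agent is required, C3' of ring B is an sp3 lactam carbon that a base as weak as lutidine does not enolise, and N1' is a tertiary lactam nitrogen, which leaves the sulfonamide as the only nitrogen able to attack the alkyne. The silyl cap blocks copper acetylide formation and oxidative alkyne dimerisation, and any C2–H product from late protodesilylation would rejoin the route at the desilylated intermediate of the last step.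

**Step 9**
Reactants: 13 5-bromo-1-[3,5-dibromo-7-methoxy-1-(methylsulfonyl)-2-(trimethylsilyl)-1H-indol-4-yl]indolin-2-one
Product: 14 3,5-dibromo-4-(2,5-dibromo-1H-indol-1-yl)-7-methoxy-1-(methylsulfonyl)-2-(trimethylsilyl)-1H-indole
Conditions: POBr3 (2.5 equiv), imidazole (1.2 equiv), ClCH2CH2Cl, 80 °C
Reagents that add atoms: phosphoryl bromide, O=P(Br)(Br)Br
Why: Deoxygenative bromination–aromatisation of an oxindole (Vilsmeier-type lactam activation), a standard conversion of N-substituted oxindoles in which O-phosphorylation of C2'=O, bromide addition–elimination and loss of a C3' proton give the 2-bromoindole, while imidazole buffers the acid so that the methyl ether and the silyl group survive.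

**Step 10**
Reactants: 14 3,5-dibromo-4-(2,5-dibromo-1H-indol-1-yl)-7-methoxy-1-(methylsulfonyl)-2-(trimethylsilyl)-1H-indole
Product: 16 3,5-dibromo-4-(2,5-dibromo-1H-indol-1-yl)-7-methoxy-1H-indole, via C2-desilylated N-mesylindole 15 (not isolated)
Conditions: Bu4NF (1 M in THF, 5 equiv), THF, rt, then 65 °C; aq NH4Cl
Reagents that add atoms: none
Why: Fluoride-induced protodesilylation of the 2-silylindole at room temperature, followed on heating by the known Bu4NF cleavage of indole N-sulfonyl groups (fluoride attack at sulfur with the indolide as leaving group), with the water in commercial Bu4NF supplying both protons and none of the four C–Br bonds activated toward fluoride.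

**Compound list**

1 | 4-methoxy-3-nitroaniline | COc1ccc(N)cc1[N+](=O)[O-] | starting material
2 | 2-(5-bromo-2-iodophenyl)acetic acid | OC(=O)Cc1cc(Br)ccc1I | starting material
3 | 2-(5-bromo-2-iodophenyl)acetyl chloride | O=C(Cl)Cc1cc(Br)ccc1I | intermediate
4 | 2-(5-bromo-2-iodophenyl)-N-(4-methoxy-3-nitrophenyl)acetamide | COc1ccc(NC(=O)Cc2cc(Br)ccc2I)cc1[N+](=O)[O-] | intermediate
5 | 5-bromo-1-(4-methoxy-3-nitrophenyl)indolin-2-one | COc1ccc(N2C(=O)Cc3cc(Br)ccc32)cc1[N+](=O)[O-] | intermediate
6 | 1-(3-amino-4-methoxyphenyl)-5-bromoindolin-2-one | COc1ccc(N2C(=O)Cc3cc(Br)ccc32)cc1N | intermediate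
7 | 1-(5-amino-2-bromo-4-methoxyphenyl)-5-bromoindolin-2-one | COc1cc(Br)c(N2C(=O)Cc3cc(Br)ccc32)cc1N | intermediate
8 | 1-(3-amino-6-bromo-2-iodo-4-methoxyphenyl)-5-bromoindolin-2-one | COc1cc(Br)c(N2C(=O)Cc3cc(Br)ccc32)c(I)c1N | intermediate
9 | ethynyltrimethylsilane | C#C[Si](C)(C)C | starting material
10 | 1-{3-amino-6-bromo-4-methoxy-2-[(trimethylsilyl)ethynyl]phenyl}-5-bromoindolin-2-one | COc1cc(Br)c(N2C(=O)Cc3cc(Br)ccc32)c(C#C[Si](C)(C)C)c1N | intermediate
11 | N-{4-bromo-3-(5-bromo-2-oxoindolin-1-yl)-6-methoxy-2-[(trimethylsilyl)ethynyl]phenyl}methanesulfonamide | COc1cc(Br)c(N2C(=O)Cc3cc(Br)ccc32)c(C#C[Si](C)(C)C)c1NS(C)(=O)=O | intermediate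
12 | bromo[5-bromo-4-(5-bromo-2-oxoindolin-1-yl)-7-methoxy-1-(methylsulfonyl)-2-(trimethylsilyl)-1H-indol-3-yl]copper | COc1cc(Br)c(N2C(=O)Cc3cc(Br)ccc32)c2c([Cu]Br)c([Si](C)(C)C)n(S(C)(=O)=O)c12 | intermediate
13 | 5-bromo-1-[3,5-dibromo-7-methoxy-1-(methylsulfonyl)-2-(trimethylsilyl)-1H-indol-4-yl]indolin-2-one | COc1cc(Br)c(N2C(=O)Cc3cc(Br)ccc32)c2c(Br)c([Si](C)(C)C)n(S(C)(=O)=O)c12 | intermediate
14 | 3,5-dibromo-4-(2,5-dibromo-1H-indol-1-yl)-7-methoxy-1-(methylsulfonyl)-2-(trimethylsilyl)-1H-indole | COc1cc(Br)c(-n2c(Br)cc3cc(Br)ccc32)c2c(Br)c([Si](C)(C)C)n(S(C)(=O)=O)c12 | intermediate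
15 | 3,5-dibromo-4-(2,5-dibromo-1H-indol-1-yl)-7-methoxy-1-(methylsulfonyl)-1H-indole | COc1cc(Br)c(-n2c(Br)cc3cc(Br)ccc32)c2c(Br)cn(S(C)(=O)=O)c12 | intermediate
16 | 3,5-dibromo-4-(2,5-dibromo-1H-indol-1-yl)-7-methoxy-1H-indole | COc1cc(Br)c(-n2c(Br)cc3cc(Br)ccc32)c2c(Br)c[nH]c12 | target

Total step count: 10. Longest linear sequence: 10 steps (from 1 or 2 to 16).

**Steps most likely to fail**

First, step 8.
- **Risk:** Closure may be slow because N1 ends up wedged between the C7 methoxy group and the C2 silyl group.
- **Risk:** CuBr2 may brominate the lactam methylene through its enol.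
- **Risk:** Early loss of the silyl cap would open the way to oxidative alkyne coupling.
- **Fallback:** Ring closure and bromination are carried out separately.
  - Setting out from 11, Bu4NF in refluxing THF should first unmask N-[4-bromo-3-(5-bromo-2-oxoindolin-1-yl)-2-ethynyl-6-methoxyphenyl]methanesulfonamide F1.
  - The sulfonamide anion of that alkyne closes 5-endo-dig to 5-bromo-1-[5-bromo-7-methoxy-1-(methylsulfonyl)-1H-indol-4-yl]indolin-2-one F2.
  - Continued heating cleaves the N–S bond to give 5-bromo-1-(5-bromo-7-methoxy-1H-indol-4-yl)indolin-2-one F3.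
  - One equivalent of NBS in THF at −78 °C should then attack C3 of the only true indole present, which is far more nucleophilic than the lactam methylene. This gives 5-bromo-1-(3,5-dibromo-7-methoxy-1H-indol-4-yl)indolin-2-one F4.
  - POBr3 and imidazole in ClCH2CH2Cl, as in step 9, aromatise ring B, and the route is rejoined at 16.

Second, step 9.
- **Risk:** The newly formed 2-bromoindole may attack still-activated lactam through C3' and dimerise.
- **Risk:** O-phosphorylation of the crowded lactam may be sluggish.
- **Risk:** The acid released may erode the silyl group or the methyl ether.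
- **Fallback:** C3' is blocked while C2'–Br is made.
  - Setting out from 13, POBr3/DMF in CHCl3 at 0 °C → reflux (Vilsmeier–Haack–Arnold bromoformylation of an oxindole) should give 2,5-dibromo-1-[3,5-dibromo-7-methoxy-1-(methylsulfonyl)-2-(trimethylsilyl)-1H-indol-4-yl]-1H-indole-3-carbaldehyde F5.
  - Stoichiometric RhCl(PPh3)3 in refluxing toluene (Tsuji–Wilkinson decarbonylation) removes the formyl group without touching the aryl bromides, and the route is rejoined at 14.

Third, step 10.
- **Risk:** Fluoride attack at silicon builds carbanion character on C2 next to C3–Br, which may cause loss or migration of that bromine.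
- **Risk:** The prolonged heating needed for N–S cleavage may degrade the 3-bromoindole.
- **Fallback:** Nucleophilic desilylation is replaced by an electrophilic one, and fluoride by hydroxide.
  - Setting out from 14, CF3CO2H in CH2Cl2 at 0 °C → rt protonates C2 ipso to silicon and gives 15, which is now isolated.
  - KOH in MeOH/THF/H2O at rt hydrolyses the sulfonamide, and the route is rejoined at 16.
  - This detour makes no compound outside the list (F0).

**Further compounds**

F1 | step 8 | N-[4-bromo-3-(5-bromo-2-oxoindolin-1-yl)-2-ethynyl-6-methoxyphenyl]methanesulfonamide | COc1cc(Br)c(N2C(=O)Cc3cc(Br)ccc32)c(C#C)c1NS(C)(=O)=O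
F2 | step 8 | 5-bromo-1-[5-bromo-7-methoxy-1-(methylsulfonyl)-1H-indol-4-yl]indolin-2-one | COc1cc(Br)c(N2C(=O)Cc3cc(Br)ccc32)c2ccn(S(C)(=O)=O)c12
F3 | step 8 | 5-bromo-1-(5-bromo-7-methoxy-1H-indol-4-yl)indolin-2-one | COc1cc(Br)c(N2C(=O)Cc3cc(Br)ccc32)c2cc[nH]c12
F4 | step 8 | 5-bromo-1-(3,5-dibromo-7-methoxy-1H-indol-4-yl)indolin-2-one | COc1cc(Br)c(N2C(=O)Cc3cc(Br)ccc32)c2c(Br)c[nH]c12
F5 | step 9 | 2,5-dibromo-1-[3,5-dibromo-7-methoxy-1-(methylsulfonyl)-2-(trimethylsilyl)-1H-indol-4-yl]-1H-indole-3-carbaldehyde | COc1cc(Br)c(-n2c(Br)c(C=O)c3cc(Br)ccc32)c2c(Br)c([Si](C)(C)C)n(S(C)(=O)=O)c12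
F0 | step 10 | none | none
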